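**Retrosynthetic overview**
- The tetramic acid ring is closed last by Lacey–Dieckmann cyclisation of an L‑threonine β‑keto amide; the β‑keto unit comes from Claisen homologation of the decalin C1 methyl ester.
- The C3=C4 alkene (naphthalene numbering) comes from the ring B C4 ketone by enol triflate formation and formate reduction.
- Ring B is closed at the C1–C8a bond by a denitrative 6‑endo radical cyclisation of a tertiary α‑ester radical onto the ring A cyclohexenyl ketone (key step; sets C1 and C8a, C4a after equilibration).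
- The radical precursor comes from an asymmetric Michael addition of methyl 2‑nitropropanoate (sets C2) to a trienone made from sorbaldehyde and 1‑acetyl‑5‑methylcyclohexene.
- Ring order: ring A is bought as (5R)‑5‑methylcyclohex‑2‑en‑1‑one (C6 stereocentre), then ring B, then the tetramic acid ring.

Assumption: (5R)‑5‑methylcyclohex‑2‑en‑1‑one is bought as a catalogue chemical, and the target is made as the 4‑hydroxy (enol) tautomer drawn.
Assumption: the sense of induction of the squaramide in step 5 is taken by analogy; if it is opposite, the quinidine‑derived pseudo‑enantiomer is used.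

**Route**

Step 1
Reactants: 1 (5R)-5-methylcyclohex-2-en-1-one
Product: 3 (5R)-5-methylcyclohex-1-en-1-yl trifluoromethanesulfonate, via lithium enolate 2 (not isolated)
Conditions: LiBH(s-Bu)3 (1.05 equiv), THF, −78 °C; then PhNTf2 (1.1 equiv), −78 °C to rt; water quench
Reagents that add atoms: N-phenylbis(trifluoromethanesulfonimide), O=S(=O)(N(c1ccccc1)S(=O)(=O)C(F)(F)F)C(F)(F)F
Why: conjugate hydride reduction by the hindered borohydride gives one enolate regioisomer, and O‑triflation fixes the double bond between the former carbonyl carbon and C2 while the C5 stereocentre is untouched.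

Step 2
Reactants: 3 (5R)-5-methylcyclohex-1-en-1-yl trifluoromethanesulfonate; 4 butyl vinyl ether
Product: 6 1-[(5R)-5-methylcyclohex-1-en-1-yl]ethan-1-one, via butoxydiene 5 (not isolated)
Conditions: Pd(OAc)2 (3 mol%), 1,3-bis(diphenylphosphino)propane (6 mol%), Et3N (2 equiv), 4 (4 equiv), DMF, 80 °C; then 1 M HCl, THF, rt
Reagents that add atoms: water, O
Why: Mizoroki–Heck coupling by the cationic pathway (triflate plus chelating bisphosphine) bonds the cyclohexenyl group to the oxygen‑bearing carbon of the vinyl ether, and acid hydrolysis of the 2‑butoxydiene gives the conjugated methyl ketone without forming a stereocentre.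

Step 3
Reactants: 6 1-[(5R)-5-methylcyclohex-1-en-1-yl]ethan-1-one; 7 (2E,4E)-hexa-2,4-dienal
Product: 9 (2E,4E,6E)-1-[(5R)-5-methylcyclohex-1-en-1-yl]octa-2,4,6-trien-1-one, via aldol adduct 8 (not isolated)
Conditions: NaOH (10% aq, 1.2 equiv), EtOH, 0 °C to rt
Reagents that add atoms: none
Why: Claisen–Schmidt aldol condensation occurs at the methyl group (the only aldol that can dehydrate into conjugation), E1cB loss of water gives the E enone, and the E,E‑diene of 7 is carried over unchanged.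

Step 4
Reactants: 10 methyl 2-bromopropanoate (racemic)
Product: 11 methyl 2-nitropropanoate (racemic)
Conditions: NaNO2 (1.7 equiv), phloroglucinol (1.1 equiv), DMF, rt
Reagents that add atoms: sodium nitrite, [Na+].[O-]N=O
Why: Kornblum nitrite displacement (SN2 at the α‑bromo ester, N‑attack favoured in DMF, phloroglucinol scavenging the nitrite ester by‑product) gives the α‑nitro ester, whose configuration does not matter later.

Step 5
Reactants: 9 (2E,4E,6E)-1-[(5R)-5-methylcyclohex-1-en-1-yl]octa-2,4,6-trien-1-one; 11 methyl 2-nitropropanoate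
Product: 12 methyl (3S,4E,6E)-2-methyl-3-{2-[(5R)-5-methylcyclohex-1-en-1-yl]-2-oxoethyl}-2-nitroocta-4,6-dienoate (both C2 epimers)
Conditions: 11 (1.5 equiv), 3-{[3,5-bis(trifluoromethyl)phenyl]amino}-4-{[(8α,9S)-6′-methoxycinchonan-9-yl]amino}cyclobut-3-ene-1,2-dione (10 mol%), toluene, −20 °C
Reagents that add atoms: none
Why: in this organocatalytic asymmetric Michael addition the amine of the squaramide deprotonates the acidic nitro ester while the squaramide NH groups bind the ketone, so the nitronate adds 1,4 to the less hindered disubstituted enone arm and the catalyst sets the new C3 centre as S, C2 forming as both epimers because it becomes a planar radical in step 6.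

Step 6
Reactants: 12 methyl (3S,4E,6E)-2-methyl-3-{2-[(5R)-5-methylcyclohex-1-en-1-yl]-2-oxoethyl}-2-nitroocta-4,6-dienoate
Product: 14 methyl (1S,2S,4aS,6R,8aS)-1,6-dimethyl-4-oxo-2-[(1E,3E)-penta-1,3-dien-1-yl]decahydronaphthalene-1-carboxylate, via cis-fused 4a-epimer 13 (not isolated)
Conditions: Bu3SnH (1.3 equiv, syringe pump over 6 h), AIBN (0.2 equiv), PhH (0.01 M), 80 °C; then DBU (0.3 equiv), CH2Cl2, rt
Reagents that add atoms: none
Why: Proposed new method: Bu3Sn• removes the tertiary nitro group to give a planar ester‑conjugated radical that closes 6‑endo‑trig onto the β‑carbon of the cyclohexenyl ketone (5‑exo attack on the fully substituted α‑carbon would give an unstabilised radical), forming the C1–C8a bond irreversibly; in the chair‑like transition state the dienyl group sits equatorial, which selects the alkene face also preferred by ring A (axial attack on the half‑chair with the ring methyl pseudo‑equatorial, new bond cis to that methyl), and allylic 1,3‑strain keeps the ester beside the C2–H so that C1 forms with CO2Me equatorial and methyl axial; H‑transfer to the α‑keto radical gives ring‑fusion epimers that DBU converges to the trans‑fused ketone; the closest known reactions are tin‑hydride denitrative radical cyclisations of tertiary nitro compounds and 6‑endo cyclisations of 4‑oxohex‑5‑enyl radicals onto enones.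

Step 7
Reactants: 14 methyl (1S,2S,4aS,6R,8aS)-1,6-dimethyl-4-oxo-2-[(1E,3E)-penta-1,3-dien-1-yl]decahydronaphthalene-1-carboxylate
Product: 15 methyl (1R,2R,4aS,6R,8aS)-1,6-dimethyl-2-[(1E,3E)-penta-1,3-dien-1-yl]-4-{[(trifluoromethyl)sulfonyl]oxy}-1,2,4a,5,6,7,8,8a-octahydronaphthalene-1-carboxylate
Conditions: KN(SiMe3)2 (1.15 equiv), THF, −78 °C; then PhNTf2 (1.2 equiv), −78 to 0 °C; water quench
Reagents that add atoms: N-phenylbis(trifluoromethanesulfonimide), O=S(=O)(N(c1ccccc1)S(=O)(=O)C(F)(F)F)C(F)(F)F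
Why: kinetic deprotonation takes the C3 methylene (the C4a methine is shielded by the two syn‑axial methyl groups) and O‑triflation (enol triflate formation) places the double bond at C3=C4 without touching C4a.

Step 8
Reactants: 15 methyl (1R,2R,4aS,6R,8aS)-1,6-dimethyl-2-[(1E,3E)-penta-1,3-dien-1-yl]-4-{[(trifluoromethyl)sulfonyl]oxy}-1,2,4a,5,6,7,8,8a-octahydronaphthalene-1-carboxylate
Product: 16 methyl (1R,2R,4aR,6R,8aS)-1,6-dimethyl-2-[(1E,3E)-penta-1,3-dien-1-yl]-1,2,4a,5,6,7,8,8a-octahydronaphthalene-1-carboxylate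
Conditions: Pd(OAc)2 (5 mol%), PPh3 (10 mol%), HCO2H (2.5 equiv), Bu3N (3.5 equiv), DMF, 60 °C
Reagents that add atoms: none
Why: palladium‑catalysed formate reduction of the enol triflate (oxidative addition, formate exchange, decarboxylation, reductive elimination) replaces OTf by H and leaves the ring alkene at C3=C4 with all stereocentres unchanged.

Step 9
Reactants: 16 methyl (1R,2R,4aR,6R,8aS)-1,6-dimethyl-2-[(1E,3E)-penta-1,3-dien-1-yl]-1,2,4a,5,6,7,8,8a-octahydronaphthalene-1-carboxylate; 17 tert-butyl acetate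
Product: 18 tert-butyl 3-[(1R,2R,4aR,6R,8aS)-1,6-dimethyl-2-[(1E,3E)-penta-1,3-dien-1-yl]-1,2,4a,5,6,7,8,8a-octahydronaphthalen-1-yl]-3-oxopropanoate
Conditions: 17 (3 equiv), LiN(i-Pr)2 (3.2 equiv), THF, −78 °C; add 16, −78 to 0 °C; aq. HCl to pH 4
Reagents that add atoms: none
Why: in this crossed Claisen condensation the non‑enolisable ester can only be the acyl acceptor, and excess of the small lithium enolate converts the product into its enolate, which drives the reaction without touching a stereocentre.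

Step 10
Reactants: 19 L-threonine
Product: 20 methyl L-threoninate hydrochloride
Conditions: SOCl2 (1.5 equiv), MeOH, 0 °C to reflux
Reagents that add atoms: methanol, CO; thionyl chloride, O=S(Cl)Cl
Why: Fischer esterification with HCl generated in methanol gives the ester salt with both stereocentres retained.

Step 11
Reactants: 18 tert-butyl 3-[(1R,2R,4aR,6R,8aS)-1,6-dimethyl-2-[(1E,3E)-penta-1,3-dien-1-yl]-1,2,4a,5,6,7,8,8a-octahydronaphthalen-1-yl]-3-oxopropanoate; 20 methyl L-threoninate hydrochloride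
Product: 22 methyl (2S,3R)-2-{3-[(1R,2R,4aR,6R,8aS)-1,6-dimethyl-2-[(1E,3E)-penta-1,3-dien-1-yl]-1,2,4a,5,6,7,8,8a-octahydronaphthalen-1-yl]-3-oxopropanamido}-3-hydroxybutanoate, via acylketene 21 (not isolated)
Conditions: 20 (1.5 equiv), Et3N (1.6 equiv), toluene, 110 °C, 2 h
Reagents that add atoms: none
Why: thermolysis of the tert‑butyl β‑keto ester gives the acylketene, which the free amine traps faster than the secondary alcohol (N‑acylation), leaving all stereocentres unchanged.

Step 12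
Reactants: 22 methyl (2S,3R)-2-{3-[(1R,2R,4aR,6R,8aS)-1,6-dimethyl-2-[(1E,3E)-penta-1,3-dien-1-yl]-1,2,4a,5,6,7,8,8a-octahydronaphthalen-1-yl]-3-oxopropanamido}-3-hydroxybutanoate
Product: 23 (5S)-3-{[(1R,2R,4aR,6R,8aS)-1,6-dimethyl-2-[(1E,3E)-penta-1,3-dien-1-yl]-1,2,4a,5,6,7,8,8a-octahydronaphthalen-1-yl]carbonyl}-4-hydroxy-5-[(1R)-1-hydroxyethyl]-1,5-dihydro-2H-pyrrol-2-one
Conditions: NaOMe (2.5 equiv), MeOH, rt, 30 min; then 1 M HCl
Reagents that add atoms: none
Why: in the Lacey–Dieckmann cyclisation the β‑keto amide enolate attacks the methyl ester to close the tetramic acid ring, and the short reaction time at rt keeps the L‑configured C5 and the side‑chain carbinol intact.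

**Compound list**
1 | (5R)-5-methylcyclohex-2-en-1-one | C[C@@H]1CC=CC(=O)C1 | starting material
2 | lithium (5R)-5-methylcyclohex-1-en-1-olate | [Li+].[O-]C1=CCC[C@@H](C)C1 | intermediate
3 | (5R)-5-methylcyclohex-1-en-1-yl trifluoromethanesulfonate | FC(F)(F)S(=O)(=O)OC1=CCC[C@@H](C)C1 | intermediate
4 | butyl vinyl ether | C=COCCCC | starting material
5 | (5R)-1-(1-butoxyethenyl)-5-methylcyclohex-1-ene | C=C(OCCCC)C1=CCC[C@@H](C)C1 | intermediate
6 | 1-[(5R)-5-methylcyclohex-1-en-1-yl]ethan-1-one | CC(=O)C1=CCC[C@@H](C)C1 | intermediate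
7 | (2E,4E)-hexa-2,4-dienal | C/C=C/C=C/C=O | starting material
8 | (4E,6E)-3-hydroxy-1-[(5R)-5-methylcyclohex-1-en-1-yl]octa-4,6-dien-1-one (both C3 epimers) | C/C=C/C=C/C(O)CC(=O)C1=CCC[C@@H](C)C1 | intermediate
9 | (2E,4E,6E)-1-[(5R)-5-methylcyclohex-1-en-1-yl]octa-2,4,6-trien-1-one | C/C=C/C=C/C=C/C(=O)C1=CCC[C@@H](C)C1 | intermediate
10 | methyl 2-bromopropanoate (racemic) | CC(Br)C(=O)OC | starting material
11 | methyl 2-nitropropanoate (racemic) | CC([N+](=O)[O-])C(=O)OC | intermediate
12 | methyl (3S,4E,6E)-2-methyl-3-{2-[(5R)-5-methylcyclohex-1-en-1-yl]-2-oxoethyl}-2-nitroocta-4,6-dienoate (both C2 epimers) | COC(=O)C(C)([N+](=O)[O-])[C@H](/C=C/C=C/C)CC(=O)C1=CCC[C@@H](C)C1 | intermediate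
13 | methyl (1S,2S,4aR,6R,8aS)-1,6-dimethyl-4-oxo-2-[(1E,3E)-penta-1,3-dien-1-yl]decahydronaphthalene-1-carboxylate (cis-fused) | C/C=C/C=C/[C@@H]1CC(=O)[C@@H]2C[C@H](C)CC[C@@H]2[C@@]1(C)C(=O)OC | intermediate
14 | methyl (1S,2S,4aS,6R,8aS)-1,6-dimethyl-4-oxo-2-[(1E,3E)-penta-1,3-dien-1-yl]decahydronaphthalene-1-carboxylate (trans-fused) | C/C=C/C=C/[C@@H]1CC(=O)[C@H]2C[C@H](C)CC[C@@H]2[C@@]1(C)C(=O)OC | intermediate
15 | methyl (1R,2R,4aS,6R,8aS)-1,6-dimethyl-2-[(1E,3E)-penta-1,3-dien-1-yl]-4-{[(trifluoromethyl)sulfonyl]oxy}-1,2,4a,5,6,7,8,8a-octahydronaphthalene-1-carboxylate | C/C=C/C=C/[C@@H]1C=C(OS(=O)(=O)C(F)(F)F)[C@H]2C[C@H](C)CC[C@@H]2[C@@]1(C)C(=O)OC | intermediate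
16 | methyl (1R,2R,4aR,6R,8aS)-1,6-dimethyl-2-[(1E,3E)-penta-1,3-dien-1-yl]-1,2,4a,5,6,7,8,8a-octahydronaphthalene-1-carboxylate | C/C=C/C=C/[C@@H]1C=C[C@H]2C[C@H](C)CC[C@@H]2[C@@]1(C)C(=O)OC | intermediate
17 | tert-butyl acetate | CC(=O)OC(C)(C)C | starting material
18 | tert-butyl 3-[(1R,2R,4aR,6R,8aS)-1,6-dimethyl-2-[(1E,3E)-penta-1,3-dien-1-yl]-1,2,4a,5,6,7,8,8a-octahydronaphthalen-1-yl]-3-oxopropanoate | C/C=C/C=C/[C@@H]1C=C[C@H]2C[C@H](C)CC[C@@H]2[C@@]1(C)C(=O)CC(=O)OC(C)(C)C | intermediate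
19 | L-threonine | C[C@@H](O)[C@H](N)C(=O)O | starting material
20 | methyl L-threoninate hydrochloride | C[C@@H](O)[C@H](N)C(=O)OC.Cl | intermediate
21 | 3-[(1R,2R,4aR,6R,8aS)-1,6-dimethyl-2-[(1E,3E)-penta-1,3-dien-1-yl]-1,2,4a,5,6,7,8,8a-octahydronaphthalen-1-yl]-3-oxoprop-1-en-1-one (acylketene) | C/C=C/C=C/[C@@H]1C=C[C@H]2C[C@H](C)CC[C@@H]2[C@@]1(C)C(=O)C=C=O | intermediate
22 | methyl (2S,3R)-2-{3-[(1R,2R,4aR,6R,8aS)-1,6-dimethyl-2-[(1E,3E)-penta-1,3-dien-1-yl]-1,2,4a,5,6,7,8,8a-octahydronaphthalen-1-yl]-3-oxopropanamido}-3-hydroxybutanoate | C/C=C/C=C/[C@@H]1C=C[C@H]2C[C@H](C)CC[C@@H]2[C@@]1(C)C(=O)CC(=O)N[C@@H]([C@@H](C)O)C(=O)OC | intermediate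
23 | (5S)-3-{[(1R,2R,4aR,6R,8aS)-1,6-dimethyl-2-[(1E,3E)-penta-1,3-dien-1-yl]-1,2,4a,5,6,7,8,8a-octahydronaphthalen-1-yl]carbonyl}-4-hydroxy-5-[(1R)-1-hydroxyethyl]-1,5-dihydro-2H-pyrrol-2-one | C/C=C/C=C/[C@@H]1C=C[C@H]2C[C@H](C)CC[C@@H]2[C@@]1(C)C(=O)C1=C(O)[C@H]([C@@H](C)O)NC1=O | target

**Step count:** 12 steps in total. The longest linear sequence is 10 steps (1, 2, 3, 5, 6, 7, 8, 9, 11, 12); steps 4 and 10 are side branches.

**Three steps most likely to fail**

Step 5 may give low enantioselectivity at C3, or addition at the wrong site of the polyenone. The fallback sets out from 6 and comes back at 14. Methyl propanoate is converted (LiN(i-Pr)2, Me3SiCl, THF, −78 °C) into 1-methoxy-1-(trimethylsilyloxy)prop-1-ene F1. F1 adds to 6 in a TiCl4‑mediated Mukaiyama–Michael reaction (CH2Cl2, −78 °C; axial attack cis to the ring methyl, then NaOMe/MeOH to equilibrate the acetyl‑bearing centre) to give methyl 2-[(1S,2S,4R)-2-acetyl-4-methylcyclohexyl]propanoate F2. Kinetic aldol of its methyl ketone (LiN(SiMe3)2, −78 °C) with 7 and MsCl/Et3N dehydration gives methyl 2-{(1S,2S,4R)-4-methyl-2-[(2E,4E,6E)-octa-2,4,6-trienoyl]cyclohexyl}propanoate F3. Its ester enolate (KOt-Bu, THF, −40 °C) closes ring B by intramolecular Michael addition to give 14. Here the ring methyl sets C8a first and the ring closure sets C1 and C2, so no chiral catalyst is needed.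

Step 6 may fail through reduction of the radical before it cyclises, or through tin‑radical attack on the enone or diene. The fallback sets out from 12 and comes back at 14. 12 is denitrated without cyclisation (Bu3SnH 3 equiv in one portion, AIBN, PhH 0.3 M, 80 °C) to methyl (3S,4E,6E)-2-methyl-3-{2-[(5R)-5-methylcyclohex-1-en-1-yl]-2-oxoethyl}octa-4,6-dienoate F4. The ring is then closed by an anionic 6‑endo‑trig Michael addition of the ester enolate onto the cyclohexenyl ketone (LiN(SiMe3)2, THF, −78 to −40 °C, then DBU), which gives 14 through the same chair and 1,3‑strain preferences.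

Step 9 may fail because the fully substituted methyl ester is a poor acyl acceptor, and the doubly allylic C2–H may be deprotonated. The fallback sets out from 16 and comes back at 22. 16 is demethylated (LiI, pyridine, 115 °C) to (1R,2R,4aR,6R,8aS)-1,6-dimethyl-2-[(1E,3E)-penta-1,3-dien-1-yl]-1,2,4a,5,6,7,8,8a-octahydronaphthalene-1-carboxylic acid F5. F5 is activated with 1,1'-carbonyldiimidazole and homologated with the magnesium salt of methyl hydrogen malonate (MgCl2, Et3N, THF, 40 °C) to methyl 3-[(1R,2R,4aR,6R,8aS)-1,6-dimethyl-2-[(1E,3E)-penta-1,3-dien-1-yl]-1,2,4a,5,6,7,8,8a-octahydronaphthalen-1-yl]-3-oxopropanoate F6. F6 is heated with 20 and Et3N (4-dimethylaminopyridine cat., toluene, 110 °C) to give 22.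

**Further compounds**
F1 | step 5 | 1-methoxy-1-(trimethylsilyloxy)prop-1-ene (E/Z mixture) | CC=C(OC)O[Si](C)(C)C
F2 | step 5 | methyl 2-[(1S,2S,4R)-2-acetyl-4-methylcyclohexyl]propanoate (both epimers at the propanoate carbon) | CC(=O)[C@H]1C[C@H](C)CC[C@@H]1C(C)C(=O)OC
F3 | step 5 | methyl 2-{(1S,2S,4R)-4-methyl-2-[(2E,4E,6E)-octa-2,4,6-trienoyl]cyclohexyl}propanoate (both epimers at the propanoate carbon) | C/C=C/C=C/C=C/C(=O)[C@H]1C[C@H](C)CC[C@@H]1C(C)C(=O)OC
F4 | step 6 | methyl (3S,4E,6E)-2-methyl-3-{2-[(5R)-5-methylcyclohex-1-en-1-yl]-2-oxoethyl}octa-4,6-dienoate (both C2 epimers) | COC(=O)C(C)[C@H](/C=C/C=C/C)CC(=O)C1=CCC[C@@H](C)C1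
F5 | step 9 | (1R,2R,4aR,6R,8aS)-1,6-dimethyl-2-[(1E,3E)-penta-1,3-dien-1-yl]-1,2,4a,5,6,7,8,8a-octahydronaphthalene-1-carboxylic acid | C/C=C/C=C/[C@@H]1C=C[C@H]2C[C@H](C)CC[C@@H]2[C@@]1(C)C(=O)O
F6 | step 9 | methyl 3-[(1R,2R,4aR,6R,8aS)-1,6-dimethyl-2-[(1E,3E)-penta-1,3-dien-1-yl]-1,2,4a,5,6,7,8,8a-octahydronaphthalen-1-yl]-3-oxopropanoate | C/C=C/C=C/[C@@H]1C=C[C@H]2C[C@H](C)CC[C@@H]2[C@@]1(C)C(=O)CC(=O)OC
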